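**Plan**
- Retrosynthesis first removes the six C–Br bonds and the two O-methyl groups on ring B, leaving a 4-aryloxy-2-silylphenol. Ring A (C1 OH, C2, C3 H, C4 O-aryl, C5, C6) is then cut at C3–C4, C1–C2 and C1–C6.
- These cuts give an aryloxy(alkenyl)carbene chromium complex (C4, C5, C6 and the ether oxygen), trimethylsilylacetylene (C2, C3) and one CO ligand (C1 with its oxygen). The enabling feature is that ring A is a hydroquinone mono-ether, with the OH at C1 para to the ether oxygen at C4.
- The carbene complex is cut into 2,5-dimethoxyphenol (ring B, bought), Cr(CO)6 and an (E)-2-silylvinyllithium. The β-silyl group is added to stabilise the vinylcarbene; it ends on the phenol oxygen and is removed at work-up.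
- Forward: acylchromate (step 1), aryloxycarbene (step 2), benzannulation that builds ring A onto the ether oxygen (step 3), sixfold bromination (step 4), demethylation (step 5). Ring B is never constructed, only brominated.
- Stereochemistry: the target has no stereocentre. The only stereo element in the route, the E alkene of the vinylsilane, is consumed in step 3.

Key step: step 3

Assumption: the target SMILES contains no stereogenic element, so the compound asked for is the achiral molecule itself. Ring A is numbered C1 (OH) to C6 as above; ring B is C1′ (ether O), C2′ and C5′ (OH), C3′, C4′ and C6′ (Br).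

**Step 1**
Reactants: 1 (E)-(2-bromovinyl)trimethylsilane; 2 chromium hexacarbonyl
Product: 5 tetramethylammonium pentacarbonyl[(2E)-1-oxido-3-(trimethylsilyl)prop-2-en-1-ylidene]chromate, via (E)-2-(trimethylsilyl)vinyllithium 3 (not isolated), via lithium acylchromate 4 (not isolated)
Conditions: t-BuLi (2.0 equiv), Et2O, −78 °C; then 2, Et2O, −78 °C → rt; then Me4NBr, degassed H2O, 0 °C
Reagents that add atoms: tetramethylammonium bromide, C[N+](C)(C)C.[Br-]
Why: Bromine–lithium exchange with retention of the E geometry, followed by addition of the vinyllithium to a CO ligand (first half of the Fischer carbene synthesis), should give the acylchromate, which cation metathesis turns into the storable tetramethylammonium salt.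

**Step 2**
Reactants: 5 tetramethylammonium pentacarbonyl[(2E)-1-oxido-3-(trimethylsilyl)prop-2-en-1-ylidene]chromate; 6 2,5-dimethoxyphenol
Product: 8 pentacarbonyl[(2E)-1-(2,5-dimethoxyphenoxy)-3-(trimethylsilyl)prop-2-en-1-ylidene]chromium, via acetoxycarbene complex 7 (not isolated)
Conditions: AcBr (1.0 equiv), CH2Cl2, −40 °C; then 6 (1.1 equiv), −40 → 0 °C; quick filtration through silica under argon
Reagents that add atoms: none
Why: O-acylation of the acylate gives a strongly electrophilic acyloxycarbene in which the phenol should replace acetate by addition–elimination at the carbene carbon (acyloxy/aryloxy exchange), while the β-silyl group shields the alkene against conjugate addition and polymerisation.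

**Step 3**
Reactants: 8 pentacarbonyl[(2E)-1-(2,5-dimethoxyphenoxy)-3-(trimethylsilyl)prop-2-en-1-ylidene]chromium; 9 trimethylsilylacetylene
Product: 12 4-(2,5-dimethoxyphenoxy)-2-(trimethylsilyl)phenol, via arene tricarbonylchromium complex 10 (not isolated), via aryl trimethylsilyl ether 11 (not isolated)
Conditions: 9 (2 equiv), degassed THF (0.05 M), 50 °C, argon; then air, hν, Et2O, rt; then K2CO3 (cat.), MeOH, 0 °C
Reagents that add atoms: none
Why: Thermal loss of a cis-CO from 8 frees a site for the alkyne, which inserts into the Cr=C bond with its CH terminus bonding to the carbene carbon (C3–C4); CO insertion at the silyl-bearing carbon then gives a chromium-bound dienylketene (C2–C1), and 6π-electrocyclisation onto the vinyl β-carbon (C1–C6) closes ring A as a cyclohexa-2,4-dienone. This is the Dötz benzannulation of an alkenyl(alkoxy)carbene chromium complex, for which aryloxy(alkenyl) complexes giving diaryl ethers and β-silylvinyl complexes are both known substrate types. Ring A is the only ring formed, by this formal [3+2+1] assembly with the electrocyclisation as the closing event; the dienone should then aromatise by a 1,3-shift of the C6 silyl group to the carbonyl oxygen, so that the phenol appears as its silyl ether on Cr(CO)3 and is released by air and catalytic methanolysis. No stereocentre is created, and the E geometry of the vinylsilane disappears. The step needs alkyne regioselectivity (silyl carbon next to the CO-derived carbon), which the size difference between SiMe3 and H should secure, and six- over five-membered ring formation, which chromium, an alkenyl carbene and THF favour. Whichever group migrates in the aromatisation, silicon remains only on carbons that are brominated in step 4.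

**Step 4**
Reactants: 12 4-(2,5-dimethoxyphenoxy)-2-(trimethylsilyl)phenol
Product: 13 2,3,6-tribromo-4-(3,4,6-tribromo-2,5-dimethoxyphenoxy)phenol
Conditions: Br2 (8 equiv), CHCl3, 0 °C → rt; then Fe powder (cat.), 55 °C, followed by LC-MS; aq. Na2S2O3
Reagents that add atoms: bromine, BrBr
Why: Electrophilic aromatic bromination with one ipso-bromodesilylation should take the silylated C2, the other ortho position C6 and C4′ first, then C6′, and finally under Lewis-acid assistance C3′ and C5, the ring A site being unambiguous because C3 and C5 are symmetry-equivalent once C2 and C6 carry bromine, and the last ring A hydrogen being deactivated by a further meta bromine.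

**Step 5**
Reactants: 13 2,3,6-tribromo-4-(3,4,6-tribromo-2,5-dimethoxyphenoxy)phenol
Product: 14 2,3,5-tribromo-6-(2,3,5-tribromo-4-hydroxyphenoxy)benzene-1,4-diol
Conditions: BBr3 (6 equiv), CH2Cl2, −78 °C → rt; then ice-water
Reagents that add atoms: none
Why: Boron tribromide demethylation (O–B complexation, then attack of bromide on the methyl group) should cleave both hindered aryl methyl ethers while the diaryl ether and the six aryl bromides remain untouched.

**Compound list**
1 | (E)-(2-bromovinyl)trimethylsilane | C[Si](C)(C)/C=C/Br | starting material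
2 | chromium hexacarbonyl | O=C=[Cr](=C=O)(=C=O)(=C=O)(=C=O)=C=O | starting material
3 | (E)-2-(trimethylsilyl)vinyllithium | [Li]/C=C/[Si](C)(C)C | intermediate
4 | lithium pentacarbonyl[(2E)-1-oxido-3-(trimethylsilyl)prop-2-en-1-ylidene]chromate | C[Si](C)(C)/C=C/C([O-])=[Cr](=C=O)(=C=O)(=C=O)(=C=O)=C=O.[Li+] | intermediate
5 | tetramethylammonium pentacarbonyl[(2E)-1-oxido-3-(trimethylsilyl)prop-2-en-1-ylidene]chromate | C[Si](C)(C)/C=C/C([O-])=[Cr](=C=O)(=C=O)(=C=O)(=C=O)=C=O.C[N+](C)(C)C | intermediate
6 | 2,5-dimethoxyphenol | COc1ccc(OC)c(O)c1 | starting material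
7 | pentacarbonyl[(2E)-1-acetoxy-3-(trimethylsilyl)prop-2-en-1-ylidene]chromium | CC(=O)OC(/C=C/[Si](C)(C)C)=[Cr](=C=O)(=C=O)(=C=O)(=C=O)=C=O | intermediate
8 | pentacarbonyl[(2E)-1-(2,5-dimethoxyphenoxy)-3-(trimethylsilyl)prop-2-en-1-ylidene]chromium | COc1ccc(OC)c(OC(/C=C/[Si](C)(C)C)=[Cr](=C=O)(=C=O)(=C=O)(=C=O)=C=O)c1 | intermediate
9 | trimethylsilylacetylene | C#C[Si](C)(C)C | starting material
10 | tricarbonyl{η6-[4-(2,5-dimethoxyphenoxy)-2-(trimethylsilyl)phenoxy]trimethylsilane}chromium (ring A bound) | COc1ccc(OC)c(Oc2ccc(O[Si](C)(C)C)c([Si](C)(C)C)c2)c1.O=C=[Cr](=C=O)=C=O | intermediate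
11 | [4-(2,5-dimethoxyphenoxy)-2-(trimethylsilyl)phenoxy]trimethylsilane | COc1ccc(OC)c(Oc2ccc(O[Si](C)(C)C)c([Si](C)(C)C)c2)c1 | intermediate
12 | 4-(2,5-dimethoxyphenoxy)-2-(trimethylsilyl)phenol | COc1ccc(OC)c(Oc2ccc(O)c([Si](C)(C)C)c2)c1 | intermediate
13 | 2,3,6-tribromo-4-(3,4,6-tribromo-2,5-dimethoxyphenoxy)phenol | Oc1c(Br)cc(Oc2c(OC)c(Br)c(Br)c(OC)c2Br)c(Br)c1Br | intermediate
14 | 2,3,5-tribromo-6-(2,3,5-tribromo-4-hydroxyphenoxy)benzene-1,4-diol | Oc1c(Br)cc(Oc2c(O)c(Br)c(Br)c(O)c2Br)c(Br)c1Br | target

**Step count and risks**
Total step count: 5. Longest linear sequence: 5 steps (1 and 2 → 5 → 8 → 12 → 13 → 14).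

Steps most likely to fail, in order of risk:

Step 3. After alkyne insertion the silyl-substituted vinylketene may be too stabilised to cyclise and may drift to cyclobutenone or furan formation. A second alkyne may also insert, or the electrophilic aryloxycarbene may decompose before CO dissociates. The fallback sets out from 8 and returns at 13, and it exchanges the acetylene component and the placeholder element. Heating 8 with tributyl(ethynyl)stannane in THF at 50 °C should give, by the same benzannulation and silyl shift, tricarbonyl{η6-[4-(2,5-dimethoxyphenoxy)-3-(tributylstannyl)phenoxy]trimethylsilane}chromium F1. Air should release from it [4-(2,5-dimethoxyphenoxy)-3-(tributylstannyl)phenoxy]trimethylsilane F2. Catalytic K2CO3 in methanol (no acid, which would cleave the C–Sn bond) should then give 4-(2,5-dimethoxyphenoxy)-3-(tributylstannyl)phenol F3. Stannylalkynes are expected to insert with the metal next to the carbene-derived carbon, so tin marks the ring A carbon meta to the hydroxyl. Bromine under the conditions of step 4 then replaces tin by ipso-substitution and brominates both positions ortho to the hydroxyl, which gives 13 without a Lewis-acid-forced substitution on ring A. Because C3 and C5 are equivalent, either orientation of alkyne insertion leads to 13.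

Step 4. The last two substitutions (C5 of ring A and C3′ of ring B) are slow. Under the forcing conditions the free para-aryloxyphenol may suffer ipso attack at C4 with oxidative loss of ring B, or bromination may run on to C3. The fallback sets out from 12 and returns at 14, and it separates the hydroxyl-directed brominations from the forced ones. Bromine (3 equiv, CH2Cl2, −78 → 0 °C) should give 2,6-dibromo-4-(4-bromo-2,5-dimethoxyphenoxy)phenol F4, which fixes the ring A regiochemistry. Methylation (MeI, K2CO3, DMF) should give 1,3-dibromo-5-(4-bromo-2,5-dimethoxyphenoxy)-2-methoxybenzene F5, whose ring A is still symmetric and can no longer be oxidised to a quinone. Bromine with iron in refluxing CHCl3 should then give 2,3,5-tribromo-1,4-dimethoxy-6-(2,3,5-tribromo-4-methoxyphenoxy)benzene F6. BBr3 as in step 5 cleaves all three methyl ethers to 14.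

Step 2. The phenol may attack the acetyl carbonyl of the acetoxycarbene and so return the acylate, it may add to the alkene in conjugate fashion, or the aryloxycarbene may decompose during isolation. The fallback sets out from 6 and returns at 13; it gives up the chromium chemistry and forms the ether C–O bond by copper coupling. Chan–Lam coupling of 6 with 4-(benzyloxy)phenylboronic acid (Cu(OAc)2, pyridine, 4 Å sieves, CH2Cl2, air) should give 2-[4-(benzyloxy)phenoxy]-1,4-dimethoxybenzene F7. Hydrogenolysis (H2, Pd/C, EtOAc) should give 4-(2,5-dimethoxyphenoxy)phenol F8. Bromine under the conditions of step 4 should convert F8 into 13 by six C–H brominations, with the same hydroxyl-directed and symmetry-based regiochemistry.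

**Further compounds**
F1 | step 3 | tricarbonyl{η6-[4-(2,5-dimethoxyphenoxy)-3-(tributylstannyl)phenoxy]trimethylsilane}chromium | COc1ccc(OC)c(Oc2ccc(O[Si](C)(C)C)cc2[Sn](CCCC)(CCCC)CCCC)c1.O=C=[Cr](=C=O)=C=O
F2 | step 3 | [4-(2,5-dimethoxyphenoxy)-3-(tributylstannyl)phenoxy]trimethylsilane | COc1ccc(OC)c(Oc2ccc(O[Si](C)(C)C)cc2[Sn](CCCC)(CCCC)CCCC)c1
F3 | step 3 | 4-(2,5-dimethoxyphenoxy)-3-(tributylstannyl)phenol | COc1ccc(OC)c(Oc2ccc(O)cc2[Sn](CCCC)(CCCC)CCCC)c1
F4 | step 4 | 2,6-dibromo-4-(4-bromo-2,5-dimethoxyphenoxy)phenol | COc1cc(Br)c(OC)cc1Oc2cc(Br)c(O)c(Br)c2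
F5 | step 4 | 1,3-dibromo-5-(4-bromo-2,5-dimethoxyphenoxy)-2-methoxybenzene | COc1cc(Br)c(OC)cc1Oc2cc(Br)c(OC)c(Br)c2
F6 | step 4 | 2,3,5-tribromo-1,4-dimethoxy-6-(2,3,5-tribromo-4-methoxyphenoxy)benzene | COc1c(Br)cc(Oc2c(OC)c(Br)c(Br)c(OC)c2Br)c(Br)c1Br
F7 | step 2 | 2-[4-(benzyloxy)phenoxy]-1,4-dimethoxybenzene | COc1ccc(OC)c(Oc2ccc(OCc3ccccc3)cc2)c1
F8 | step 2 | 4-(2,5-dimethoxyphenoxy)phenol | COc1ccc(OC)c(Oc2ccc(O)cc2)c1
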